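The closed, stirred vessel had run once before, as the grey run, with half of this flask's free catalyst.

the same everywhere: left-handed substrate 39 mM; right-handed substrate 39 mM; partner 117 mM

| run | free catalyst | remark | time |
|---|---|---|---|
| grey | 20 µM | run made earlier |  |
| flask | 39 µM |  | 6.0 min |

grey run (percent of the left-handed substrate and right-handed substrate together charged)

| time / s | left-handed substrate / % | left-handed product / % | right-handed substrate / % |
|---|---|---|---|
| 20.0 | 39.9 | 10.2 | 48.3 |
| 40.0 | 35.5 | 14.7 | 47.6 |
| 50.0 | 34.1 | 15.2 | 47.4 |
| 80.0 | 32.1 | 17.9 | 47.3 |

(each reading ± 0.3 percentage points)

- free catalyst is single-handed; left-handed substrate and right-handed substrate are mirror images of each other, charged as a racemate, each of them at the stated concentration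
- the reaction counts as stopped when no species that holds the left-handed substrate and right-handed substrate together changes by six tenths of a point or more over the second half of the time
- no earlier run changes the charge of free catalyst; that part of a forecast is a guess

- the state of affairs at 6.0 min: stopped, and by what, or still going (it is still moving / forward and back rates have come level / all of the left-handed substrate has reacted / the partner has run out first / no working catalyst is left)
- conversion of left-handed substrate and right-handed substrate together at 6.0 min
- amount of left-handed product at 6.0 min, in percent of the left-handed substrate and right-handed substrate together charged
- amount of right-handed substrate at 6.0 min, in percent of the left-handed substrate and right-handed substrate together charged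

In the grey run, left-handed substrate plus left-handed product held at 50.0% at 80.0 s. I therefore followed the stall exponent, minus the natural logarithm of the fraction of left-handed substrate's own charge still left, which read 0.443 at that reading. Loosely, left-handed product in the flask lay between the grey 17.9% and 50.0%, the charge of left-handed substrate.

To tighten this, I replaced the curve by its mean slopes. The exponent climbed at 0.0113 /s over the first interval and at 0.00584 /s over the second, about half the first slope. I took the slope to halve at least once per 30.0 s, so the tail after the last reading sums to less than the last gain, 0.0604. The grey exponent therefore lay between 0.443 and 0.504. I scaled both by the catalyst ratio 1.95, a guess that no earlier run tests. That put left-handed product in the flask between 28.9% and 31.3%.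

The forecast said no working catalyst is left, because “the catalyst is dying”, with conversion 35.7% (28% to 42%), left-handed product 30% (24% to 36%) and right-handed substrate 44.3% (43% to 46%). Its left-handed product stood inside my bracket, above the low end and below the high end.

The flask gave: the partner has run out first, conversion 36.2%, left-handed product 30.0%, right-handed substrate 43.8%.

    partner + catalyst intermediate B → free catalyst + right-handed product (k = 230 /M/s)
    free catalyst + right-handed substrate ⇌ catalyst intermediate B (K = 13.0 /M, k = 43000 /M/s)
    free catalyst + left-handed substrate ⇌ catalyst intermediate A (K = 35.0 /M, k = 17000 /M/s)
    partner + catalyst intermediate A → free catalyst + left-handed product (k = 640 /M/s)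
    free catalyst ⇌ dormant form (K = 0.400, k = 0.0520 /s)
    partner + free catalyst → spent catalyst (k = 0.330 /M/s)
    partner → decomposed reagent (k = 0.0240 /s)

At 6.00 min partner stood at 0% of its charge, with decomposed reagent at 88.8 mM, while free catalyst was still 26.2% of the catalyst charged. Left-handed substrate kept 40% of its own charge, more than partner, a stall exponent of 0.916, between 0.864 and 0.983. For the neighbour charged with 0.097 mM of free catalyst, the same scaling by 4.85 gave a fraction left between 8.68% and 11.7%. That neighbour kept 11% of its left-handed substrate at 6.00 min.

Readings and results stem from a simulated flask for an exercise; the scatter is artificial.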